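In a one-step world, with G made at a rate proportional to the J and the Z charged, both apparent orders are one; the teal flask, now being followed, is asked for these orders at 10% conversion.

the same everywhere: Q 0.050 M; D 0.050 M; Z 2.5 mM; E 0.75 mM

| charge | J | remark |
|---|---|---|
| teal | 0.040 M | the very flask that is asked about, followed so far |
| red | 0.060 M | run made earlier |
| flask | 0.0400 M |  |

- teal (time / s: G / %): 10.0: 5.5; 12.0: 6.1; 25.0: 10.5; 40.0: 14.9
- red (time / s: G / %): 10.0: 8.1; 12.0: 8.5; 30.0: 17.0; 80.0: 28.1

(each reading ± 0.3 percentage points)

- Z is single-handed; Q and D are mirror images of each other, charged as a racemate, each of them at the stated concentration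
- no earlier run changes the charge of Z; that part of a forecast is a guess

1. apparent order in J when 10% of the Q and D together are converted (percent change of the rate of making G for one percent more J charged)
2. apparent order in Z when 10% of the Q and D together are converted (percent change of the rate of making G for one percent more Z charged)

The runs seem to disagree with themselves: the G read in the teal and red flasks at 10.0 s, taken as a measure of rate, gives an order in J of 0.955, yet near 10% conversion the forecast reads the slopes as 1.6 to one for 1.50 times the J. We follow one molecule of J, taking one J per turn. At that fixed time the G read in the teal and red flasks counts for a similar share of their J, but at fixed conversion we count the same amount of J taken from each, so on this count a richer charge keeps a larger share. We call the chance that a molecule of a charge is still free to act at that moment its working share; when the amount taken is fixed and the rate is first order in what is free, the apparent order in that charge is one over this share. For J the teal share is 0.750 and the red share 0.833, so we reckon a ratio of J left, red over teal, of 1.67 and a teal order of 1.33. If each E holds one Z, as a tight-binding inhibitor does, which is our guess because no run changes Z, the share of Z is 0.700 and its order 1.43.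

The forecast gives 1.2 and 1, both below our figures, noting that “E might titrate some Z, pushing the order above 1, but that is a guess”.

The flask gives 1.3 in J and 1.5 in Z, against our 1.33 and 1.43.

    Z + E → Z.E (k = 5100 M⁻¹ s⁻¹)
    2 J → X (k = 0.0300 M⁻¹ s⁻¹)
    J + Z + Q → Z + G (k = 170 M⁻² s⁻¹)
    J + Z + D → Z + Vo (k = 20.0 M⁻² s⁻¹)

By 0.300 min E stood at 0%, Z at 70.0% of its charge, a working share of 0.700, and Z.E at 30.0%, and these held to 30.0 min. Meanwhile J + Z + Q made G, which reached 8.38% at that first time with J at 73.2%, then 27.3% at 3.00 min with J at 12.5%, and 31.2% at 30.0 min with J at 0%.

All runs were computed for substances that don't exist, noise included.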